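**Retrosynthetic overview**
- The 14-membered carbocycle is closed last, at C12–C13, by a ligand-controlled Nozaki–Hiyama–Kishi reaction of an iodo-aldehyde, followed by acetylation.
- C7=C8 with its ester comes from a Still–Gennari olefination that joins a butenolide aldehyde (C1–C7, C13–C17) to a phosphonate (C8–C12).
- The butenolide is cut at O–C2 and C15–C16: a one-pot carboxylative annulation with CO2 (alkenyllithium carboxylation, then intramolecular SN2). The enabling feature is the (Z)-tetrasubstituted C1=C15 alkene that holds the C15–I bond and the allylic C2–Cl bond on the same side.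
- That iodoalkene comes from copper-catalysed anti-carbomagnesiation/iodination of an (S)-enynol (C1–C14 bond; the dioxolane is the masked C13 aldehyde). C2 is set by CBS reduction and C3=C4 by Negishi carboalumination.
- Ring order: butenolide first (step 7), 14-membered carbocycle second (step 15).

Key step: step 7

Remark: cembrane numbering is used throughout (C2 = lactone CH–O, C1 = butenolide β-carbon, C15/C16/C17 = lactone α-carbon, carbonyl and α-methyl, C13 = acetoxy carbon, C19 = ester carbon); the target is the (2S,13S) isomer, and 1, 10 and 23 are taken as purchasable.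

Step 1
Reactants: 1 tert-butyldimethyl(pent-4-yn-1-yloxy)silane
Product: 3 (E)-tert-butyl[(5-iodo-4-methylpent-4-en-1-yl)oxy]dimethylsilane, via alkenylalane 2 (not isolated)
Conditions: Me3Al, Cp2ZrCl2 (cat.), CH2Cl2, 0→23 °C; then I2, THF, −30 °C
Reagents that add atoms: trimethylaluminium, C[Al](C)C; iodine, II
Why: Negishi zirconium-catalysed carboalumination adds CH3 and Al syn and regioselectively across the terminal alkyne and iodinolysis proceeds with retention, so the (E)-vinyl iodide that becomes C3=C4 with its C4 methyl should form as a single isomer.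

Step 2
Reactants: 4 but-2-ynoic acid; 5 N,O-dimethylhydroxylamine hydrochloride
Product: 6 N-methoxy-N-methylbut-2-ynamide
Conditions: DCC, Et3N, CH2Cl2, 0→23 °C
Reagents that add atoms: none
Why: Carbodiimide-mediated amide coupling should give the Weinreb amide that later delivers C2, C1, C15 and C17.

Step 3
Reactants: 3 (E)-tert-butyl[(5-iodo-4-methylpent-4-en-1-yl)oxy]dimethylsilane; 6 N-methoxy-N-methylbut-2-ynamide
Product: 8 (E)-9-(tert-butyldimethylsilyloxy)-6-methylnon-5-en-2-yn-4-one, via alkenyllithium 7 (not isolated)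
Conditions: t-BuLi (2 equiv), Et2O, −78 °C; then 6, −78→0 °C; H2O
Reagents that add atoms: none
Why: Iodine–lithium exchange with retention of the alkene geometry followed by Weinreb ketone synthesis should stop at the ynone because the chelated tetrahedral adduct collapses only on work-up.

Step 4
Reactants: 8 (E)-9-(tert-butyldimethylsilyloxy)-6-methylnon-5-en-2-yn-4-one
Product: 9 (S,E)-9-(tert-butyldimethylsilyloxy)-6-methylnon-5-en-2-yn-4-ol
Conditions: (S)-Me-CBS (1 equiv), BH3·SMe2, THF, −30 °C
Reagents that add atoms: none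
Why: Corey–Bakshi–Shibata reduction, with the slim propynyl group as the small and the β,β-disubstituted alkenyl group as the large substituent, should deliver hydride to the face that gives the (S)-carbinol at C2 by reagent control, carbonyl reduction outrunning hydroboration at −30 °C.

Step 5
Reactants: 9 (S,E)-9-(tert-butyldimethylsilyloxy)-6-methylnon-5-en-2-yn-4-ol; 10 (1,3-dioxolan-2-ylmethyl)magnesium bromide
Product: 12 (2Z,4S,5E)-9-(tert-butyldimethylsilyloxy)-3-(1,3-dioxolan-2-ylmethyl)-2-iodo-6-methylnona-2,5-dien-4-ol, via magnesium chelate 11 (not isolated)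
Conditions: 10 (5 equiv), CuI (0.5 equiv), THF, −20→23 °C; then I2, −78→0 °C
Reagents that add atoms: iodine, II
Why: Copper-catalysed, alkoxide-directed anti-carbomagnesiation of the propargylic alcohol puts the acetal-bearing carbon (C14) on C1 and magnesium on C15 in a five-membered chelate, and iodinolysis with retention should give the (Z)-tetrasubstituted iodoalkene with C15–I cis to C2, the C2 stereocentre being untouched.

Step 6
Reactants: 12 (2Z,4S,5E)-9-(tert-butyldimethylsilyloxy)-3-(1,3-dioxolan-2-ylmethyl)-2-iodo-6-methylnona-2,5-dien-4-ol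
Product: 13 tert-butyl{[(4E,6R,7Z)-6-chloro-7-(1,3-dioxolan-2-ylmethyl)-8-iodo-4-methylnona-4,7-dien-1-yl]oxy}dimethylsilane
Conditions: PPh3, hexachloroacetone, CH2Cl2, −20→0 °C; used at once
Reagents that add atoms: hexachloroacetone, ClC(Cl)(Cl)C(=O)C(Cl)(Cl)Cl
Why: Appel-type chlorination proceeds by SN2 attack of chloride on the alkoxyphosphonium ion, so the (S)-alcohol should give the (R)-chloride with inversion and, under these cold neutral conditions, without allylic transposition.

Step 7
Reactants: 13 tert-butyl{[(4E,6R,7Z)-6-chloro-7-(1,3-dioxolan-2-ylmethyl)-8-iodo-4-methylnona-4,7-dien-1-yl]oxy}dimethylsilane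
Product: 16 (S)-5-[(E)-5-(tert-butyldimethylsilyloxy)-2-methylpent-1-en-1-yl]-4-(1,3-dioxolan-2-ylmethyl)-3-methylfuran-2(5H)-one, via alkenyllithium 14 (not isolated), via lithium carboxylate 15 (not isolated)
Conditions: t-BuLi (2.1 equiv), THF/Et2O/pentane, −100 °C, 5 min; CO2 (g), −100→−78 °C; then 23 °C, 2 h
Reagents that add atoms: carbon dioxide, O=C=O
Why: Iodine–lithium exchange at −100 °C gives a configurationally stable (Z)-alkenyllithium that is carboxylated by CO2 (C15–C16 bond), and on warming the lithium carboxylate, held cis to C2 by the tetrasubstituted C1=C15 bond, displaces the allylic chloride intramolecularly (O–C2 bond), a formal [3+2] annulation of CO2. The closest known reaction types are the carboxylation of alkenyllithiums with carbon dioxide and the lactonisation of (Z)-4-halo-2-enoates to butenolides. The butenolide closes in a 5-exo-tet SN2 step. The C2 stereocentre is controlled by the configuration of the C–Cl carbon, which is inverted, so the (R)-chloride should give the (S)-lactone. The step needs exchange at C–I faster than attack or deprotonation at the allylic chloride, carboxylation faster than 1,3-elimination to a cyclopropene, and SN2 at C2 rather than SN2′ at C4; the low temperature with immediate CO2 quench and the cis geometry that favours the five-membered ring should secure this.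

Step 8
Reactants: 16 (S)-5-[(E)-5-(tert-butyldimethylsilyloxy)-2-methylpent-1-en-1-yl]-4-(1,3-dioxolan-2-ylmethyl)-3-methylfuran-2(5H)-one
Product: 17 (S)-4-(1,3-dioxolan-2-ylmethyl)-5-[(E)-5-hydroxy-2-methylpent-1-en-1-yl]-3-methylfuran-2(5H)-one
Conditions: HF·pyridine, pyridine, THF, 0→23 °C
Reagents that add atoms: none
Why: Fluoride-induced cleavage of the primary silyl ether under buffered, non-basic conditions should leave the dioxolane and the epimerisable butenolide C2–H untouched.

Step 9
Reactants: 17 (S)-4-(1,3-dioxolan-2-ylmethyl)-5-[(E)-5-hydroxy-2-methylpent-1-en-1-yl]-3-methylfuran-2(5H)-one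
Product: 18 (E)-5-[(S)-3-(1,3-dioxolan-2-ylmethyl)-4-methyl-5-oxo-2,5-dihydrofuran-2-yl]-4-methylpent-4-enal
Conditions: Dess–Martin periodinane, CH2Cl2, 23 °C
Reagents that add atoms: none
Why: Dess–Martin oxidation is a mild, non-basic oxidation of the primary alcohol to the C7 aldehyde that should not affect the butenolide or the acetal.

Step 10
Reactants: 19 pent-3-yn-1-ol
Product: 21 (E)-4-iodopent-3-en-1-ol, via zirconocene adduct 20 (not isolated)
Conditions: Cp2Zr(H)Cl (2.5 equiv), THF, 23→50 °C; then I2, 0 °C; H2O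
Reagents that add atoms: iodine, II
Why: Hydrozirconation with excess Cp2Zr(H)Cl adds H and Zr syn and equilibrates zirconium to the less hindered methyl-bearing carbon, so iodinolysis with retention should give the (E)-2-iodoalkene that becomes C11=C12 with its C12 methyl.

Step 11
Reactants: 21 (E)-4-iodopent-3-en-1-ol
Product: 22 (E)-2,5-diiodopent-2-ene
Conditions: I2, PPh3, imidazole, CH2Cl2, 0 °C
Reagents that add atoms: iodine, II
Why: Appel iodination converts the primary alcohol into the iodide by SN2 displacement of the alkoxyphosphonium ion without touching the vinyl iodide.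

Step 12
Reactants: 22 (E)-2,5-diiodopent-2-ene; 23 methyl bis(2,2,2-trifluoroethyl)phosphonoacetate
Product: 24 methyl (E)-2-[bis(2,2,2-trifluoroethoxy)phosphoryl]-6-iodohept-5-enoate
Conditions: NaH, DMF, 0→23 °C
Reagents that add atoms: none
Why: C-Alkylation of the sodium enolate of the phosphonoacetate with the primary homoallylic iodide (SN2) should install the C9–C12 chain on the future C8.

Step 13
Reactants: 18 (E)-5-[(S)-3-(1,3-dioxolan-2-ylmethyl)-4-methyl-5-oxo-2,5-dihydrofuran-2-yl]-4-methylpent-4-enal; 24 methyl (E)-2-[bis(2,2,2-trifluoroethoxy)phosphoryl]-6-iodohept-5-enoate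
Product: 25 methyl (2Z,6E)-7-[(S)-3-(1,3-dioxolan-2-ylmethyl)-4-methyl-5-oxo-2,5-dihydrofuran-2-yl]-2-[(E)-4-iodopent-3-en-1-yl]-6-methylhepta-2,6-dienoate
Conditions: KHMDS, 18-crown-6, THF, −78 °C
Reagents that add atoms: none
Why: Still–Gennari olefination under dissociating conditions is kinetically controlled and should give the trisubstituted enoate with the ester cis to C6 (Z), while the weakly basic phosphonate anion should not epimerise C2.

Step 14
Reactants: 25 methyl (2Z,6E)-7-[(S)-3-(1,3-dioxolan-2-ylmethyl)-4-methyl-5-oxo-2,5-dihydrofuran-2-yl]-2-[(E)-4-iodopent-3-en-1-yl]-6-methylhepta-2,6-dienoate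
Product: 26 methyl (2Z,6E)-2-[(E)-4-iodopent-3-en-1-yl]-6-methyl-7-[(S)-4-methyl-5-oxo-3-(2-oxoethyl)-2,5-dihydrofuran-2-yl]hepta-2,6-dienoate
Conditions: 1 M HCl, THF, 23 °C; used at once
Reagents that add atoms: water, O
Why: Acid-catalysed hydrolysis of the 1,3-dioxolane unmasks the C13 aldehyde under conditions to which the butenolide, the enoate and the vinyl iodide are inert.

Step 15
Reactants: 26 methyl (2Z,6E)-2-[(E)-4-iodopent-3-en-1-yl]-6-methyl-7-[(S)-4-methyl-5-oxo-3-(2-oxoethyl)-2,5-dihydrofuran-2-yl]hepta-2,6-dienoate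
Product: 27 16-oxosarcoglaucol ((2S,13S)-13-hydroxy macrocycle, the deacetyl target)
Conditions: CrCl2, NiCl2 (cat.), chiral oxazoline–sulfonamide ligand (enantiomer chosen for Re-face addition), Et3N, THF, 23 °C, 2 mM
Reagents that add atoms: none
Why: Nozaki–Hiyama–Kishi reaction: nickel inserts into the C12–I bond, the alkenyl group passes to chromium with retention of the (E)-geometry and adds to the C13 aldehyde to close the 14-membered carbocycle, the chiral chromium–sulfonamide complex directing attack to the Re face so that the (13S)-alcohol should predominate.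

Step 16
Reactants: 27 16-oxosarcoglaucol
Product: 28 16-oxosarcoglaucol acetate
Conditions: Ac2O, pyridine, DMAP (cat.), CH2Cl2, 0 °C
Reagents that add atoms: acetic anhydride, CC(=O)OC(C)=O
Why: DMAP-catalysed acylation of the secondary allylic alcohol with acetic anhydride proceeds with retention at C13 and should give the target.

**Compound list**
1 | tert-butyldimethyl(pent-4-yn-1-yloxy)silane | C#CCCCO[Si](C)(C)C(C)(C)C | starting material
2 | dimethyl[(E)-5-(tert-butyldimethylsilyloxy)-2-methylpent-1-en-1-yl]alumane | C[Al](C)/C=C(\C)CCCO[Si](C)(C)C(C)(C)C | intermediate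
3 | (E)-tert-butyl[(5-iodo-4-methylpent-4-en-1-yl)oxy]dimethylsilane | I/C=C(\C)CCCO[Si](C)(C)C(C)(C)C | intermediate
4 | but-2-ynoic acid | CC#CC(=O)O | starting material
5 | N,O-dimethylhydroxylamine hydrochloride | CNOC.Cl | starting material
6 | N-methoxy-N-methylbut-2-ynamide | CC#CC(=O)N(C)OC | intermediate
7 | [(E)-5-(tert-butyldimethylsilyloxy)-2-methylpent-1-en-1-yl]lithium | [Li]/C=C(\C)CCCO[Si](C)(C)C(C)(C)C | intermediate
8 | (E)-9-(tert-butyldimethylsilyloxy)-6-methylnon-5-en-2-yn-4-one | CC#CC(=O)/C=C(\C)CCCO[Si](C)(C)C(C)(C)C | intermediate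
9 | (S,E)-9-(tert-butyldimethylsilyloxy)-6-methylnon-5-en-2-yn-4-ol | CC#C[C@@H](O)/C=C(\C)CCCO[Si](C)(C)C(C)(C)C | intermediate
10 | (1,3-dioxolan-2-ylmethyl)magnesium bromide | Br[Mg]CC1OCCO1 | starting material
11 | (S)-cyclic alkenylmagnesium alkoxide (2,5-dihydro-1,2-oxamagnesole with the dioxolanylmethyl group on C1) | CC1=C(CC2OCCO2)[C@@H](O[Mg]1)/C=C(\C)CCCO[Si](C)(C)C(C)(C)C | intermediate
12 | (2Z,4S,5E)-9-(tert-butyldimethylsilyloxy)-3-(1,3-dioxolan-2-ylmethyl)-2-iodo-6-methylnona-2,5-dien-4-ol | C/C(I)=C(\CC1OCCO1)[C@@H](O)/C=C(\C)CCCO[Si](C)(C)C(C)(C)C | intermediate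
13 | tert-butyl{[(4E,6R,7Z)-6-chloro-7-(1,3-dioxolan-2-ylmethyl)-8-iodo-4-methylnona-4,7-dien-1-yl]oxy}dimethylsilane | C/C(I)=C(\CC1OCCO1)[C@H](Cl)/C=C(\C)CCCO[Si](C)(C)C(C)(C)C | intermediate
14 | (Z)-alkenyllithium from 13 (Li on C15) | C/C([Li])=C(\CC1OCCO1)[C@H](Cl)/C=C(\C)CCCO[Si](C)(C)C(C)(C)C | intermediate
15 | lithium (2Z,4R,5E)-9-(tert-butyldimethylsilyloxy)-4-chloro-3-(1,3-dioxolan-2-ylmethyl)-2,6-dimethylnona-2,5-dienoate | C/C(C(=O)[O-])=C(\CC1OCCO1)[C@H](Cl)/C=C(\C)CCCO[Si](C)(C)C(C)(C)C.[Li+] | intermediate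
16 | (S)-5-[(E)-5-(tert-butyldimethylsilyloxy)-2-methylpent-1-en-1-yl]-4-(1,3-dioxolan-2-ylmethyl)-3-methylfuran-2(5H)-one | CC1=C(CC2OCCO2)[C@H](/C=C(\C)CCCO[Si](C)(C)C(C)(C)C)OC1=O | intermediate
17 | (S)-4-(1,3-dioxolan-2-ylmethyl)-5-[(E)-5-hydroxy-2-methylpent-1-en-1-yl]-3-methylfuran-2(5H)-one | CC1=C(CC2OCCO2)[C@H](/C=C(\C)CCCO)OC1=O | intermediate
18 | (E)-5-[(S)-3-(1,3-dioxolan-2-ylmethyl)-4-methyl-5-oxo-2,5-dihydrofuran-2-yl]-4-methylpent-4-enal | CC1=C(CC2OCCO2)[C@H](/C=C(\C)CCC=O)OC1=O | intermediate
19 | pent-3-yn-1-ol | CC#CCCO | starting material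
20 | O,C-bis(chlorozirconocene) adduct of pent-3-yn-1-ol ((E)-alkenylzirconocene zirconium alkoxide) | C/C(=C\CCO[Zr](Cl)(C1C=CC=C1)C1C=CC=C1)[Zr](Cl)(C1C=CC=C1)C1C=CC=C1 | intermediate
21 | (E)-4-iodopent-3-en-1-ol | C/C(I)=C\CCO | intermediate
22 | (E)-2,5-diiodopent-2-ene | C/C(I)=C\CCI | intermediate
23 | methyl bis(2,2,2-trifluoroethyl)phosphonoacetate | COC(=O)CP(=O)(OCC(F)(F)F)OCC(F)(F)F | starting material
24 | methyl (E)-2-[bis(2,2,2-trifluoroethoxy)phosphoryl]-6-iodohept-5-enoate | COC(=O)C(CC/C=C(\C)I)P(=O)(OCC(F)(F)F)OCC(F)(F)F | intermediate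
25 | methyl (2Z,6E)-7-[(S)-3-(1,3-dioxolan-2-ylmethyl)-4-methyl-5-oxo-2,5-dihydrofuran-2-yl]-2-[(E)-4-iodopent-3-en-1-yl]-6-methylhepta-2,6-dienoate | CC1=C(CC2OCCO2)[C@H](/C=C(\C)CC/C=C(C(=O)OC)/CC/C=C(\C)I)OC1=O | intermediate
26 | methyl (2Z,6E)-2-[(E)-4-iodopent-3-en-1-yl]-6-methyl-7-[(S)-4-methyl-5-oxo-3-(2-oxoethyl)-2,5-dihydrofuran-2-yl]hepta-2,6-dienoate | CC1=C(CC=O)[C@H](/C=C(\C)CC/C=C(C(=O)OC)/CC/C=C(\C)I)OC1=O | intermediate
27 | 16-oxosarcoglaucol ((2S,13S)-alcohol) | COC(=O)/C1=C\CC/C(C)=C/[C@@H]2OC(=O)C(C)=C2C[C@H](O)/C(C)=C/CC1 | intermediate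
28 | 16-oxosarcoglaucol acetate | COC(=O)/C1=C\CC/C(C)=C/[C@@H]2OC(=O)C(C)=C2C[C@H](OC(C)=O)/C(C)=C/CC1 | target

**Step count**
Total: 16 steps. Longest linear sequence: 12 steps (1, 3–9, 13–16) from 1.

**Steps most likely to fail**

Step 7. The doubly allylic chloride may ionise or transpose (loss of configuration at C2), tert-butyllithium may deprotonate C2, or the chloroalkenyllithium may undergo 1,3-elimination to a cyclopropene before it is carboxylated. The fallback sets out from 12, so it also bypasses step 6. Palladium-catalysed carbonylative lactonisation (PdCl2(PPh3)2, CO 1 atm, Et3N, THF/MeCN, 50 °C) should close the butenolide with the C2 hydroxyl as ring oxygen and retention at C2. It comes back to the route at 16 and makes no compound outside the list (F0).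

Step 5. The acetal-bearing Grignard or its organocopper may undergo β-alkoxide elimination, or carbometalation may be too slow and return the enynol. The fallback sets out from 9 and uses a vinyl group as the two-carbon unit. Uncatalysed anti-carbomagnesiation with vinylmagnesium chloride (THF, reflux) and iodinolysis should give the iodo-dienol (2Z,4S,5E)-9-(tert-butyldimethylsilyloxy)-3-ethenyl-2-iodo-6-methylnona-2,5-dien-4-ol F1. Silylation (TESCl, imidazole) gives its triethylsilyl ether F2. Hydroboration of the terminal vinyl group with 9-BBN and NaBO3 oxidation gives the primary alcohol F3. Dess–Martin oxidation gives the aldehyde F4. Acetalisation with 1,2-bis(trimethylsilyloxy)ethane and catalytic TMSOTf at −78 °C gives the dioxolane triethylsilyl ether F5. Selective removal of the secondary triethylsilyl group (HF·pyridine, pyridine, −10 °C) comes back to the route at 12.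

Step 15. The ligand and the macrocyclic transition state may be mismatched, giving poor facial selectivity and the 13-epimer. The fallback sets out from 26. Ligand-free macrocyclisation (CrCl2, NiCl2 cat., DMSO/THF) gives 27 together with its C13 epimer, 13-epi-16-oxosarcoglaucol F6, which is separated. F6 is then converted by a Mitsunobu reaction with acetic acid (PPh3, DIAD, toluene, 0 °C), with inversion, into 28, where it comes back to the route; the 27 formed alongside is acetylated as in step 16.

Further compounds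
F0 | step 7 | none | none
F1 | step 5 | (2Z,4S,5E)-9-(tert-butyldimethylsilyloxy)-3-ethenyl-2-iodo-6-methylnona-2,5-dien-4-ol | C/C(I)=C(\C=C)[C@@H](O)/C=C(\C)CCCO[Si](C)(C)C(C)(C)C
F2 | step 5 | triethylsilyl ether of F1 | C/C(I)=C(\C=C)[C@@H](O[Si](CC)(CC)CC)/C=C(\C)CCCO[Si](C)(C)C(C)(C)C
F3 | step 5 | (3Z,5E)-primary alcohol from hydroboration of F2 (2-hydroxyethyl group on C1) | C/C(I)=C(\CCO)[C@@H](O[Si](CC)(CC)CC)/C=C(\C)CCCO[Si](C)(C)C(C)(C)C
F4 | step 5 | aldehyde from F3 (2-oxoethyl group on C1) | C/C(I)=C(\CC=O)[C@@H](O[Si](CC)(CC)CC)/C=C(\C)CCCO[Si](C)(C)C(C)(C)C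
F5 | step 5 | triethylsilyl ether of 12 | C/C(I)=C(\CC1OCCO1)[C@@H](O[Si](CC)(CC)CC)/C=C(\C)CCCO[Si](C)(C)C(C)(C)C
F6 | step 15 | 13-epi-16-oxosarcoglaucol ((2S,13R)-alcohol) | COC(=O)/C1=C\CC/C(C)=C/[C@@H]2OC(=O)C(C)=C2C[C@@H](O)/C(C)=C/CC1
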